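**Plan**

- Retrosynthesis: ring A is opened at C5–C4a (Pd enolate vinylation). The silyl groups and the C8 ketone are then removed (oxidation), C7–C8 is cut (aldol of a 3-formyl-4-bromopyranone with an ethyl ketone), and last C5–C1' (enolate farnesylation) and the formyl/bromo pair on the pyranone (haloformylation).
- Forward: the pyranone ring is bought as triacetic acid lactone. The chain is joined to it by the aldol, oxidised to the β-diketone and bis-silylated, and carbocyclic ring A is closed last.
- Enabling feature: C4a is the 4-carbon of the 2-pyranone, a vinylogous acyl position that carries the bromide. C5 is the γ-carbon of the β-diketone spanning C6 and C8, which hangs on C8a. C5 and C4a are therefore 1,6-related, and joining them closes six-membered ring A.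
- Stereochemistry: C5 (S) is the only stereocentre. It is racemic up to the diketone, becomes planar in the dienol ether, and is set in the ring closure by the chiral bisphosphine on palladium. The 2E,6E alkenes come unchanged from farnesyl bromide.

Key step: step 6

Numbering: isochromene numbering of the target is used throughout (C1 lactone carbonyl, O2, C3, C4, C4a, C5 quaternary, C6 ketone, C7, C8 enol, C8a); farnesyl carbons are primed.

Assumption: the sense of induction of the bisphosphine cannot be predicted from close analogues; the DIFLUORPHOS enantiomer that delivers the 5S series would be chosen by trial.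

**Route**

Step 1
Reactants: 1 triacetic acid lactone (4-hydroxy-6-methyl-2H-pyran-2-one)
Product: 2 4-bromo-6-methyl-2-oxo-2H-pyran-3-carbaldehyde
Conditions: PBr3 (2.5 equiv), DMF (3 equiv), CHCl3, 0 → 60 °C; ice-water
Reagents that add atoms: N,N-dimethylformamide CN(C)C=O; phosphorus tribromide BrP(Br)Br; water O
Why: Vilsmeier–Haack haloformylation: the bromomethyleneiminium salt C-formylates the nucleophilic C3 of the vinylogous acid and turns the 4-OH into the vinylogous acyl bromide by addition–elimination, and hydrolysis of the iminium gives the aldehyde; the chloro version (POCl3/DMF) is standard for 4-hydroxy-2-pyranones and 4-hydroxycoumarins.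

Step 2
Reactants: 3 pentan-3-one; 4 (2E,6E)-farnesyl bromide
Product: 5 racemic (6E,10E)-4,7,11,15-tetramethylhexadeca-6,10,14-trien-3-one
Conditions: LDA, THF, −78 °C; then 4 (0.7 equiv), DMPU, −78 → 0 °C
Reagents that add atoms: none
Why: SN2 alkylation of the lithium enolate of a symmetrical ketone by a primary allylic bromide; attack at the primary carbon keeps the 2E,6E geometry, and the excess of enolate limits double alkylation.

Step 3
Reactants: 5 racemic (6E,10E)-4,7,11,15-tetramethylhexadeca-6,10,14-trien-3-one; 2 4-bromo-6-methyl-2-oxo-2H-pyran-3-carbaldehyde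
Product: 6 4-bromo-3-[(6E,10E)-1-hydroxy-2,4,7,11,15-pentamethyl-3-oxohexadeca-6,10,14-trien-1-yl]-6-methyl-2H-pyran-2-one (mixture of racemic diastereomers)
Conditions: 5, Bu2BOTf, i-Pr2NEt, CH2Cl2, −78 → 0 °C; then 2, −78 °C; pH 7 buffer, MeOH, H2O2, 0 °C
Reagents that add atoms: none
Why: Boron-mediated aldol addition: Bu2BOTf/i-Pr2NEt enolises 5 only on its less hindered ethyl side, and the boron enolate should add 1,2 to the aldehyde through a closed six-membered transition state rather than 1,4 to the bromopyranone; the new C7 and C8 centres and racemic C5 are all erased later, and O8 cannot displace the bromide because that would need a four-membered ring.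

Step 4
Reactants: 6 4-bromo-3-[(6E,10E)-1-hydroxy-2,4,7,11,15-pentamethyl-3-oxohexadeca-6,10,14-trien-1-yl]-6-methyl-2H-pyran-2-one
Product: 7 racemic 4-bromo-6-methyl-3-[(6E,10E)-2,4,7,11,15-pentamethyl-3-oxohexadeca-6,10,14-trienoyl]-2H-pyran-2-one (diastereomer mixture)
Conditions: Dess–Martin periodinane, CH2Cl2, 0 °C → rt; filtration work-up without aqueous base; used at once
Reagents that add atoms: none
Why: Dess–Martin oxidation of a β-hydroxy ketone to the 2-methyl-1,3-diketone under neutral conditions that spare the trisubstituted alkenes and the vinylogous acyl bromide; the α-methyl diketone is little enolised, which should slow attack of O6 on C4.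

Step 5
Reactants: 7 racemic 4-bromo-6-methyl-3-[(6E,10E)-2,4,7,11,15-pentamethyl-3-oxohexadeca-6,10,14-trienoyl]-2H-pyran-2-one
Product: 8 4-bromo-6-methyl-3-[(6E,10E)-2,4,7,11,15-pentamethyl-1,3-bis(triethylsilyloxy)hexadeca-1,3,6,10,14-pentaen-1-yl]-2H-pyran-2-one (mixture of isomers at the two enol ether double bonds)
Conditions: TESOTf (2.5 equiv), i-Pr2NEt (3.5 equiv), CH2Cl2, −78 → 0 °C, 7 added to the premixed reagents
Reagents that add atoms: triethylsilyl trifluoromethanesulfonate CC[Si](CC)(CC)OS(=O)(=O)C(F)(F)F
Why: Soft enolisation: double O-silylation of β-diketones by silyl triflate and a tertiary amine to 1,3-bis(silyloxy)-1,3-dienes is established; the first silyl group takes the place of the acidic C7–H, the second follows removal of the C5 methine from the silyl-activated vinylogous ester, and with the silyl triflate present before the diketone meets base each enol oxygen should be capped before it can attack C4; TES is chosen so that the diene survives isolation yet is still cleaved by fluoride in step 6.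

Step 6
Reactants: 8 4-bromo-6-methyl-3-[(6E,10E)-2,4,7,11,15-pentamethyl-1,3-bis(triethylsilyloxy)hexadeca-1,3,6,10,14-pentaen-1-yl]-2H-pyran-2-one
Product: 10 (5S)-8-hydroxy-3,5,7-trimethyl-5-[(2E,6E)-3,7,11-trimethyldodeca-2,6,10-trien-1-yl]-1H-isochromene-1,6(5H)-dione (5-farnesyl-isochromene; the target), via (5S)-6-triethylsilyloxy-3,5,7-trimethyl-5-farnesyl-1H-isochromene-1,8(5H)-dione 9 (not isolated)
Conditions: Pd2(dba)3 (5 mol %), DIFLUORPHOS (12 mol %, one enantiomer, as required for 5S), CsF (1.5 equiv), toluene, 50 °C; then aq citric acid, THF, rt
Reagents that add atoms: none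
Why: Proposed new method: Pd(0) should insert into the C4–Br bond of the pyranone (a vinylogous acyl bromide), the Pd–Br unit should exchange with the sparingly soluble CsF, and the Pd–F so formed should strip the neighbouring O8 silyl group to give an O8-bound palladium dienolate that can rotate about C7–C8 and slip along the dienolate to carbon-bound C5; C(sp2)–C(sp3) reductive elimination then forms C5–C4a and leaves the neutral silyl enol ether 9, which the acidic work-up hydrolyses to 10. The closest known reaction types are the fluoride-promoted Pd-catalysed α-arylation of ketone silyl enol ethers and the enantioselective Pd-catalysed α-arylation and α-vinylation of α-branched ketone enolates to quaternary centres, extended here to the γ-terminus of a β-diketone bis-silyl dienol ether and to a 4-pyranonyl bromide. Ring A closes as a formal 6-exo ipso substitution at C4a, realised as reductive elimination from a seven-membered palladacycle (Pd, C4a, C8a, C8, C7, C6, C5). The C5 stereocentre is set by the chiral bisphosphine alone: the C5-bound palladium enolates should epimerise through O-bound and η3 forms faster than they eliminate, so both enol ether geometries of 8 (and hence both C5 epimers of 7) drain through the diastereomeric palladacycle favoured by the ligand, which with the required enantiomer is the one leading to 5S. The step needs carbon- over oxygen-attack, which the O6 silyl ether secures because it stays on until the C–C bond exists while closure through C7 or O8 would need a four-membered ring, and it needs the catalysed path to beat uncatalysed addition–elimination, which the neutral TES enol ether and a fluoride delivered at palladium rather than in solution are meant to secure; discrimination of methyl against the farnesyl CH2 rests on the ligand and the rigid palladacycle.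

**Compound list**

1 | triacetic acid lactone (4-hydroxy-6-methyl-2H-pyran-2-one) | CC1=CC(O)=CC(=O)O1 | starting material
2 | 4-bromo-6-methyl-2-oxo-2H-pyran-3-carbaldehyde | O=Cc1c(Br)cc(C)oc1=O | intermediate
3 | pentan-3-one | CCC(=O)CC | starting material
4 | (2E,6E)-farnesyl bromide | CC(C)=CCC/C(C)=C/CC/C(C)=C/CBr | starting material
5 | racemic (6E,10E)-4,7,11,15-tetramethylhexadeca-6,10,14-trien-3-one | CC(C)=CCC/C(C)=C/CC/C(C)=C/CC(C)C(=O)CC | intermediate
6 | 4-bromo-3-[(6E,10E)-1-hydroxy-2,4,7,11,15-pentamethyl-3-oxohexadeca-6,10,14-trien-1-yl]-6-methyl-2H-pyran-2-one (racemic diastereomer mixture) | CC(C)=CCC/C(C)=C/CC/C(C)=C/CC(C)C(=O)C(C)C(O)c1c(Br)cc(C)oc1=O | intermediate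
7 | racemic 4-bromo-6-methyl-3-[(6E,10E)-2,4,7,11,15-pentamethyl-3-oxohexadeca-6,10,14-trienoyl]-2H-pyran-2-one | CC(C)=CCC/C(C)=C/CC/C(C)=C/CC(C)C(=O)C(C)C(=O)c1c(Br)cc(C)oc1=O | intermediate
8 | 4-bromo-6-methyl-3-[(6E,10E)-2,4,7,11,15-pentamethyl-1,3-bis(triethylsilyloxy)hexadeca-1,3,6,10,14-pentaen-1-yl]-2H-pyran-2-one (enol ether geometries not defined) | CC(C)=CCC/C(C)=C/CC/C(C)=C/CC(C)=C(O[Si](CC)(CC)CC)C(C)=C(O[Si](CC)(CC)CC)c1c(Br)cc(C)oc1=O | intermediate
9 | (5S)-6-triethylsilyloxy-3,5,7-trimethyl-5-[(2E,6E)-3,7,11-trimethyldodeca-2,6,10-trien-1-yl]-1H-isochromene-1,8(5H)-dione | CC(C)=CCC/C(C)=C/CC/C(C)=C/C[C@]1(C)C(O[Si](CC)(CC)CC)=C(C)C(=O)c2c1cc(C)oc2=O | intermediate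
10 | (5S)-8-hydroxy-3,5,7-trimethyl-5-[(2E,6E)-3,7,11-trimethyldodeca-2,6,10-trien-1-yl]-1H-isochromene-1,6(5H)-dione (5-farnesyl-isochromene) | CC(C)=CCC/C(C)=C/CC/C(C)=C/C[C@]1(C)C(=O)C(C)=C(O)c2c1cc(C)oc2=O | target

**Totals and risks**

Total step count: 6. Longest linear sequence: 5 steps (1 → 2 → 6 → 7 → 8 → 10, or equally 3 → 5 → 6 → 7 → 8 → 10).

Steps most likely to fail:

1. Step 6 (carries the label). What may go wrong:
   - fluoride may free the dienolate away from palladium, so that uncatalysed addition–elimination closes the ring without enantiocontrol;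
   - the diene may be protodesilylated back to the diketone, which then closes through O6;
   - bromide at C4 may be exchanged for fluoride, which stops oxidative addition;
   - the ligand may discriminate poorly between the methyl and the farnesyl CH2 faces.

   Fallback, with known chemistry: the ring would be closed without metal and the enantiomers separated afterwards. Setting out from 8, catalytic TESOTf with 2,6-di-tert-butyl-4-methylpyridine in CH2Cl2 at −78 °C should promote the intramolecular Mukaiyama–Michael addition of the diene terminus C5 to C4 of the lactone-activated pyranone with loss of bromide. This is the usual mode of reaction of 1,3-bis(silyloxy)dienes with enones that carry a β-leaving group; both oxygens stay silylated, so only carbon can attack. It would give the racemic 8-triethylsilyl enol ether F1. Aqueous citric acid would hydrolyse it to the racemic 5-farnesyl-isochromene F2, and preparative HPLC on a polysaccharide chiral stationary phase would deliver the 5S enantiomer, rejoining the route at 10.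

2. Step 5. What may go wrong:
   - the silylation may stall after the first silyl group because the amine does not remove the hindered C5 methine;
   - free silyl triflate may trigger ring closure of the diene before it is isolated.

   Fallback: the two silyl groups would be introduced in separate operations of different type, as in the classical two-stage preparation of 1,3-bis(silyloxy)dienes. Setting out from 7, TESOTf (1.05 equiv) and 2,6-lutidine at −78 °C should stop at the mono-silyl stage, the 6-O-triethylsilyl enol ether F3 and/or its 8-O regioisomer F4. Either one, on kinetic deprotonation at C5 with KHMDS in THF at −78 °C in the presence of TESCl (in situ quench), is O-silylated to the same diene, so the route is rejoined at 8.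

3. Step 3. What may go wrong:
   - the boron enolate may add 1,4 to C4 of the aldehyde with loss of bromide instead of 1,2 to the formyl group;
   - the activated aldol may dehydrate or revert during the oxidative work-up.

   Fallback: the C7–C8 bond would be made at the acyl oxidation level, which also removes step 4. Setting out from 2, Pinnick oxidation (NaClO2, NaH2PO4, 2-methyl-2-butene, t-BuOH/H2O) should give 4-bromo-6-methyl-2-oxo-2H-pyran-3-carboxylic acid F5. Oxalyl bromide with catalytic DMF should give the acid bromide F6; bromide is used throughout so that halide exchange at C4 is degenerate. Soft-enolisation C-acylation of ketone 5 with it (MgBr2·OEt2, i-Pr2NEt, CH2Cl2, 0 °C) enolises the ethyl side and holds the product as its magnesium chelate. It would give the diketone directly, rejoining the route at 7.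

**Further compounds**

F1 | step 6 | racemic 8-triethylsilyloxy-3,5,7-trimethyl-5-[(2E,6E)-3,7,11-trimethyldodeca-2,6,10-trien-1-yl]-1H-isochromene-1,6(5H)-dione | CC(C)=CCC/C(C)=C/CC/C(C)=C/CC1(C)C(=O)C(C)=C(O[Si](CC)(CC)CC)c2c1cc(C)oc2=O
F2 | step 6 | racemic 8-hydroxy-3,5,7-trimethyl-5-[(2E,6E)-3,7,11-trimethyldodeca-2,6,10-trien-1-yl]-1H-isochromene-1,6(5H)-dione | CC(C)=CCC/C(C)=C/CC/C(C)=C/CC1(C)C(=O)C(C)=C(O)c2c1cc(C)oc2=O
F3 | step 5 | 4-bromo-6-methyl-3-[(6E,10E)-2,4,7,11,15-pentamethyl-3-(triethylsilyloxy)hexadeca-2,6,10,14-tetraenoyl]-2H-pyran-2-one | CC(C)=CCC/C(C)=C/CC/C(C)=C/CC(C)C(O[Si](CC)(CC)CC)=C(C)C(=O)c1c(Br)cc(C)oc1=O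
F4 | step 5 | 4-bromo-6-methyl-3-[(6E,10E)-2,4,7,11,15-pentamethyl-3-oxo-1-(triethylsilyloxy)hexadeca-1,6,10,14-tetraen-1-yl]-2H-pyran-2-one | CC(C)=CCC/C(C)=C/CC/C(C)=C/CC(C)C(=O)C(C)=C(O[Si](CC)(CC)CC)c1c(Br)cc(C)oc1=O
F5 | step 3 | 4-bromo-6-methyl-2-oxo-2H-pyran-3-carboxylic acid | Cc1cc(Br)c(C(=O)O)c(=O)o1
F6 | step 3 | 4-bromo-6-methyl-2-oxo-2H-pyran-3-carbonyl bromide | Cc1cc(Br)c(C(Br)=O)c(=O)o1
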